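**Retrosynthetic overview**

1. Pyran ring last: O1–C2 and C4–C4a come from a chiral-acid-controlled dehydrative annulation of 4-methoxy-2-methylphenol (from o-cresol) with a β,β-disubstituted enal carried by the finished bicyclic enone; this sets C2.
2. The enal arm comes from a C6 2-methylallyl group (cross-metathesis); the C6–C bond from Negishi coupling of a vinylogous triflate, the C5–C bond from palladium allylation of a trans-hydrindane-4,6-dione, the tertiary alcohol from Markovnikov hydration.
3. The six-membered carbocycle is closed by Claisen condensation (enol lactone to 1,3-dione) across the two trans arms of a 1,2-dimethylcyclopentane.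
4. The cyclopentane with both quaternary carbons comes from a stereospecific oxidative ring contraction (1,2-shift of the quaternary ring carbon) of a (1,2,3-trimethylcyclohex-2-enyl)acetic acid; the tethered carboxyl forces anti addition and hence the trans relationship.
5. That acid comes by Ireland–Claisen chirality transfer from a tertiary allylic alcohol made by catalytic asymmetric methyl addition to 2,3-dimethylcyclohexenone (from 1,2-dimethylcyclohexene). Ring order: cyclohexene (bought), cyclopentane, cyclohexenone, pyran.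

Assumption: the 1,3-diones are drawn as diketo tautomers (C-5 has no defined configuration there), and the enantiomer of each chiral catalyst is the one that gives the descriptor stated.

**Route**

Step 1
Reactants: 1 1,2-dimethylcyclohexene
Product: 2 2,3-dimethylcyclohex-2-en-1-one
Conditions: Rh2(cap)4 (cap = caprolactamate, 1 mol%), t-BuOOH (70% aq., 5 equiv), K2CO3, CH2Cl2, 25 °C
Reagents that add atoms: tert-butyl hydroperoxide, CC(C)(C)OO
Why: Allylic C–H oxidation by tert-butylperoxyl radicals takes a ring allylic hydrogen of the symmetrical tetrasubstituted alkene, and since both ring CH2 groups next to the alkene are equivalent only one enone can form; no stereocentre is made.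

Step 2
Reactants: 2 2,3-dimethylcyclohex-2-en-1-one
Product: 3 (1R)-1,2,3-trimethylcyclohex-2-en-1-ol
Conditions: Me2Zn (3 equiv), Ti(OiPr)4 (1.2 equiv), C2-symmetric bis(camphorsulfonamide) diol ligand from trans-cyclohexane-1,2-diamine (5 mol%), toluene–hexane, 25 °C; aq. NH4Cl
Reagents that add atoms: dimethylzinc, C[Zn]C
Why: Catalytic enantioselective 1,2-addition of a dialkylzinc to an α-substituted cyclic enone (titanium bis(sulfonamide) diol catalysis) delivers methyl to one carbonyl face because the α-methyl group makes the two carbonyl flanks very different, and the 1R carbinol so formed fixes every later stereocentre of the carbocyclic core.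

Step 3
Reactants: 3 (1R)-1,2,3-trimethylcyclohex-2-en-1-ol
Product: 7 2-[(1R)-1,2,3-trimethylcyclohex-2-en-1-yl]acetic acid, via tertiary acetate 4 (not isolated), via silyl ketene acetal 5 (not isolated), via silyl ester 6 (not isolated)
Conditions: n-BuLi, THF, −78 °C; Ac2O, −78 → 0 °C; then LiN(iPr)2, Me3SiCl–Et3N, −78 → 40 °C; 1 M HCl
Reagents that add atoms: acetic anhydride, CC(=O)OC(C)=O
Why: Ireland–Claisen rearrangement, in which the [3,3] shift of the silyl ketene acetal forms the new C–C bond at C-3 on the same ring face from which the C-1 oxygen leaves (suprafacial chirality transfer), so the 1R carbinol gives the R quaternary carbon without loss of ee and the silyl ester is hydrolysed on work-up.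

Step 4
Reactants: 7 2-[(1R)-1,2,3-trimethylcyclohex-2-en-1-yl]acetic acid
Product: 10 (4aR,7aS)-4a,7a-dimethyl-1-methylidenehexahydrocyclopenta[c]pyran-3(1H)-one, via iodanyl lactone 8 (not isolated), via acyloxocarbenium ion 9 (not isolated)
Conditions: PhI(OCOCF3)2 (1.2 equiv), CH2Cl2–(CF3)2CHOH (4:1), −40 → 0 °C; then 2,6-lutidine
Reagents that add atoms: none
Why: Proposed new method: trivalent iodine adds to the tetrasubstituted alkene on the face opposite the CH2CO2H arm because only that iodonium can be opened 5-exo and anti by the tethered carboxyl, giving cis-fused iodanyl lactone 8, whose tertiary C–I(Ph) bond is a hypernucleofuge that leaves as the antiperiplanar C1–C2 ring bond migrates (1,2-alkyl shift, retention at the migrating quaternary carbon, inversion at the terminus, six- to five-membered ring contraction) while the lactone oxygen stabilises cation 9, which loses a methyl proton to give 10 with the acyl carbon and the CH2 arm trans (methyls anti); the closest known reactions are the trivalent-iodine or thallium trinitrate ring contraction of cyclohexenes to acylcyclopentanes assisted by a hydroxyl group and the iodane-mediated lactonisation/1,2-aryl shift of alkenoic acids, and the new element is acyloxy-assisted migration of a quaternary ring carbon that creates two adjacent quaternary stereocentres.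

Step 5
Reactants: 10 (4aR,7aS)-4a,7a-dimethyl-1-methylidenehexahydrocyclopenta[c]pyran-3(1H)-one
Product: 13 (3aS,7aR)-3a,7a-dimethyl-5-(2-methylprop-2-en-1-yl)hexahydro-1H-indene-4,6(5H,7H)-dione, via keto ester 11 (not isolated), via dione 12 (not isolated)
Conditions: NaOMe (1.1 equiv), MeOH–THF, 65 °C; then Pd(PPh3)4 (3 mol%), 2-methylallyl acetate (1.05 equiv), 40 °C; aq. HCl
Reagents that add atoms: 2-methylallyl acetate, CC(=C)COC(C)=O
Why: Methoxide opens the enol lactone to the methyl ester and the methyl-ketone enolate 11, which closes the six-membered ring by intramolecular Claisen (Dieckmann-type) condensation to the sodium enolate of 12, and Tsuji–Trost allylation of this soft enolate is C-selective at C-5; the quaternary stereocentres are untouched and the trans ring fusion follows from the trans arms.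

Step 6
Reactants: 13 (3aS,7aR)-3a,7a-dimethyl-5-(2-methylprop-2-en-1-yl)hexahydro-1H-indene-4,6(5H,7H)-dione
Product: 14 (3aS,7aR)-3a,7a-dimethyl-5-(2-methylprop-2-en-1-yl)-4-oxo-2,3,3a,4,7,7a-hexahydro-1H-inden-6-yl trifluoromethanesulfonate
Conditions: Tf2O (1.1 equiv), 2,6-lutidine, CH2Cl2, −78 °C
Reagents that add atoms: trifluoromethanesulfonic anhydride, O=S(=O)(OS(=O)(=O)C(F)(F)F)C(F)(F)F
Why: Enol triflate formation on the vinylogous acid occurs at the less hindered oxygen on C-6, because the oxygen on C-4 is shielded by the adjacent quaternary C-3a, giving the vinylogous acyl triflate needed for cross-coupling.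

Step 7
Reactants: 14 (3aS,7aR)-3a,7a-dimethyl-5-(2-methylprop-2-en-1-yl)-4-oxo-2,3,3a,4,7,7a-hexahydro-1H-inden-6-yl trifluoromethanesulfonate
Product: 16 (3aS,7aR)-3a,7a-dimethyl-5-{2-methyl-2-[(trimethylsilyl)oxy]propyl}-4-oxo-2,3,3a,4,7,7a-hexahydro-1H-inden-6-yl trifluoromethanesulfonate, via tertiary alcohol 15 (not isolated)
Conditions: Co(acac)2 (20 mol%), PhSiH3, O2 (1 atm), THF, 0 → 25 °C; then 1-(trimethylsilyl)imidazole, 0 °C
Reagents that add atoms: dioxygen, O=O; 1-(trimethylsilyl)imidazole, C[Si](C)(C)n1ccnc1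
Why: Mukaiyama hydration, in which cobalt-hydride hydrogen-atom transfer to the 1,1-disubstituted alkene gives the tertiary radical that is trapped by O2 (Markovnikov) while the tetrasubstituted electron-poor triflate-bearing alkene is inert, and silylation in the same flask stops the tertiary alcohol from displacing the neighbouring triflate.

Step 8
Reactants: 16 (3aS,7aR)-3a,7a-dimethyl-5-{2-methyl-2-[(trimethylsilyl)oxy]propyl}-4-oxo-2,3,3a,4,7,7a-hexahydro-1H-inden-6-yl trifluoromethanesulfonate
Product: 18 (3aS,7aR)-5-(2-hydroxy-2-methylpropyl)-3a,7a-dimethyl-6-(2-methylprop-2-en-1-yl)-1,2,3,3a,7,7a-hexahydro-4H-inden-4-one, via silyl ether 17 (not isolated)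
Conditions: 2-methylallylmagnesium chloride + ZnCl2 (THF, 0 °C), Pd(PPh3)4 (5 mol%), 0 → 25 °C; then 1 M HCl–THF, 0 °C
Reagents that add atoms: 2-methylallylmagnesium chloride, CC(=C)C[Mg]Cl
Why: Negishi cross-coupling, in which oxidative addition of zerovalent palladium into the vinylogous acyl triflate is fast, the symmetrical 2-methylallyl group transfers without regiochemical ambiguity, the near-neutral conditions leave the hindered ketone alone and keep the skipped diene out of conjugation, and dilute acid in the work-up removes the silyl ether.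

Step 9
Reactants: 18 (3aS,7aR)-5-(2-hydroxy-2-methylpropyl)-3a,7a-dimethyl-6-(2-methylprop-2-en-1-yl)-1,2,3,3a,7,7a-hexahydro-4H-inden-4-one
Product: 19 (2E)-4-[(3aS,7aR)-5-(2-hydroxy-2-methylpropyl)-3a,7a-dimethyl-4-oxo-2,3,3a,4,7,7a-hexahydro-1H-inden-6-yl]-3-methylbut-2-enal
Conditions: (E)-but-2-enal (5 equiv), second-generation Hoveyda–Grubbs catalyst RuCl2(H2IMes)(=CH-C6H4-2-OiPr) (7 mol%), 1,4-benzoquinone (10 mol%), CH2Cl2, 40 °C
Reagents that add atoms: (E)-but-2-enal, C/C=C/C=O
Why: Olefin cross-metathesis of the 1,1-disubstituted alkene and an excess of the electron-poor enal gives the trisubstituted enal (E major, and both geometries converge in step 11), the tetrasubstituted enone alkene does not react, and benzoquinone suppresses ruthenium-hydride isomerisation of the skipped diene.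

Step 10
Reactants: 20 2-methylphenol
Product: 22 4-methoxy-2-methylphenol, via quinone monoketal 21 (not isolated)
Conditions: PhI(OAc)2 (2.1 equiv), MeOH, 0 °C; then Zn dust, AcOH, 25 °C
Reagents that add atoms: methanol, CO
Why: Oxidative dearomatisation by trivalent iodine in methanol (para-selective trapping of the phenoxenium ion, then a second oxidation) gives the para-quinone monoketal, and zinc reduction re-aromatises it by loss of methanol to the 4-methoxyphenol.

Step 11
Reactants: 19 (2E)-4-[(3aS,7aR)-5-(2-hydroxy-2-methylpropyl)-3a,7a-dimethyl-4-oxo-2,3,3a,4,7,7a-hexahydro-1H-inden-6-yl]-3-methylbut-2-enal; 22 4-methoxy-2-methylphenol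
Product: 25 (3aS,7aR)-5-(2-hydroxy-2-methylpropyl)-6-{[(2R)-6-methoxy-2,8-dimethyl-2H-chromen-2-yl]methyl}-3a,7a-dimethyl-1,2,3,3a,7,7a-hexahydro-4H-inden-4-one, via benzylic alcohol 23 (not isolated), via allyl cation 24 (not isolated)
Conditions: confined chiral imidodiphosphorimidate Brønsted acid (BINOL-derived IDPi, 5 mol%), 5 Å molecular sieves, toluene, −20 → 0 °C
Reagents that add atoms: none
Why: Proposed new method: the strong confined chiral acid first promotes ortho-selective Friedel–Crafts 1,2-hydroxyalkylation of the phenol at its only free ortho position (the β,β-disubstituted enal resists conjugate addition) to give 23, then ionises it to the aryl-conjugated allyl cation 24 (a protonated vinyl ortho-quinone methide) held as a contact ion pair by the chiral anion, and C–O ring closure inside this ion pair distinguishes the methyl group from the bulky CH2-hydrindenone group and sets C2 as R under catalyst control because the core stereocentres are five bonds away; the closest known reactions are the racemic phenylboronic acid- or titanium-mediated phenol–enal chromene annulation and the chiral N-triflylphosphoramide-catalysed enantioselective cyclisation of aryl-substituted 2-(3-hydroxyalk-1-enyl)phenols to 2,2-disubstituted 2H-chromenes, and the new element is a dialkyl-substituted cation generated directly from phenol and enal.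

**Compound list**

1 | 1,2-dimethylcyclohexene | CC1=C(C)CCCC1 | starting material
2 | 2,3-dimethylcyclohex-2-en-1-one | CC1=C(C)C(=O)CCC1 | intermediate
3 | (1R)-1,2,3-trimethylcyclohex-2-en-1-ol | C[C@@]1(O)CCCC(C)=C1C | intermediate
4 | (1R)-1,2,3-trimethylcyclohex-2-en-1-yl acetate | C[C@@]1(OC(C)=O)CCCC(C)=C1C | intermediate
5 | trimethyl[(1-{[(1R)-1,2,3-trimethylcyclohex-2-en-1-yl]oxy}ethenyl)oxy]silane | C[C@@]1(OC(=C)O[Si](C)(C)C)CCCC(C)=C1C | intermediate
6 | trimethylsilyl 2-[(1R)-1,2,3-trimethylcyclohex-2-en-1-yl]acetate | CC1=C(C)[C@@](C)(CC(=O)O[Si](C)(C)C)CCC1 | intermediate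
7 | 2-[(1R)-1,2,3-trimethylcyclohex-2-en-1-yl]acetic acid | CC1=C(C)[C@@](C)(CC(=O)O)CCC1 | intermediate
8 | (3aR,7S,7aS)-3a,7,7a-trimethyl-7-[phenyl(trifluoroacetoxy)-λ3-iodanyl]hexahydro-1-benzofuran-2(3H)-one (cis-fused lactone; iodine trans to the lactone oxygen) | C[C@]1(I(c2ccccc2)OC(=O)C(F)(F)F)CCC[C@]2(C)CC(=O)O[C@]12C | intermediate
9 | (4aR,7aS)-1,4a,7a-trimethyl-3-oxohexahydrocyclopenta[c]pyran-1-ylium (cyclic acyloxocarbenium ion; trans ring fusion) | C[C+]1[C@@]2(C)CCC[C@]2(C)CC(=O)O1 | intermediate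
10 | (4aR,7aS)-4a,7a-dimethyl-1-methylidenehexahydrocyclopenta[c]pyran-3(1H)-one (trans ring fusion) | C=C1[C@@]2(C)CCC[C@]2(C)CC(=O)O1 | intermediate
11 | methyl 2-[(1R,2S)-2-acetyl-1,2-dimethylcyclopentyl]acetate (acetyl and CH2CO2Me trans) | CC(=O)[C@@]1(C)CCC[C@]1(C)CC(=O)OC | intermediate
12 | (3aS,7aR)-3a,7a-dimethylhexahydro-1H-indene-4,6(5H,7H)-dione (trans ring fusion) | O=C1[C@@]2(C)CCC[C@]2(C)CC(=O)C1 | intermediate
13 | (3aS,7aR)-3a,7a-dimethyl-5-(2-methylprop-2-en-1-yl)hexahydro-1H-indene-4,6(5H,7H)-dione | O=C1[C@@]2(C)CCC[C@]2(C)CC(=O)C1CC(C)=C | intermediate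
14 | (3aS,7aR)-3a,7a-dimethyl-5-(2-methylprop-2-en-1-yl)-4-oxo-2,3,3a,4,7,7a-hexahydro-1H-inden-6-yl trifluoromethanesulfonate | O=C1[C@@]2(C)CCC[C@]2(C)CC(OS(=O)(=O)C(F)(F)F)=C1CC(C)=C | intermediate
15 | (3aS,7aR)-5-(2-hydroxy-2-methylpropyl)-3a,7a-dimethyl-4-oxo-2,3,3a,4,7,7a-hexahydro-1H-inden-6-yl trifluoromethanesulfonate | O=C1[C@@]2(C)CCC[C@]2(C)CC(OS(=O)(=O)C(F)(F)F)=C1CC(C)(C)O | intermediate
16 | (3aS,7aR)-3a,7a-dimethyl-5-{2-methyl-2-[(trimethylsilyl)oxy]propyl}-4-oxo-2,3,3a,4,7,7a-hexahydro-1H-inden-6-yl trifluoromethanesulfonate | O=C1[C@@]2(C)CCC[C@]2(C)CC(OS(=O)(=O)C(F)(F)F)=C1CC(C)(C)O[Si](C)(C)C | intermediate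
17 | (3aS,7aR)-3a,7a-dimethyl-6-(2-methylprop-2-en-1-yl)-5-{2-methyl-2-[(trimethylsilyl)oxy]propyl}-1,2,3,3a,7,7a-hexahydro-4H-inden-4-one | O=C1[C@@]2(C)CCC[C@]2(C)CC(CC(C)=C)=C1CC(C)(C)O[Si](C)(C)C | intermediate
18 | (3aS,7aR)-5-(2-hydroxy-2-methylpropyl)-3a,7a-dimethyl-6-(2-methylprop-2-en-1-yl)-1,2,3,3a,7,7a-hexahydro-4H-inden-4-one | O=C1[C@@]2(C)CCC[C@]2(C)CC(CC(C)=C)=C1CC(C)(C)O | intermediate
19 | (2E)-4-[(3aS,7aR)-5-(2-hydroxy-2-methylpropyl)-3a,7a-dimethyl-4-oxo-2,3,3a,4,7,7a-hexahydro-1H-inden-6-yl]-3-methylbut-2-enal | O=C1[C@@]2(C)CCC[C@]2(C)CC(C/C(C)=C/C=O)=C1CC(C)(C)O | intermediate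
20 | 2-methylphenol (o-cresol) | Cc1ccccc1O | starting material
21 | 4,4-dimethoxy-2-methylcyclohexa-2,5-dien-1-one | COC1(OC)C=CC(=O)C(C)=C1 | intermediate
22 | 4-methoxy-2-methylphenol | COc1ccc(O)c(C)c1 | intermediate
23 | (3aS,7aR)-6-[(2E)-4-hydroxy-4-(2-hydroxy-5-methoxy-3-methylphenyl)-2-methylbut-2-en-1-yl]-5-(2-hydroxy-2-methylpropyl)-3a,7a-dimethyl-1,2,3,3a,7,7a-hexahydro-4H-inden-4-one (both carbinol epimers) | COc1cc(C)c(O)c(c1)C(O)/C=C(\C)CC1=C(CC(C)(C)O)C(=O)[C@@]2(C)CCC[C@]2(C)C1 | intermediate
24 | allyl cation from 23 by loss of water (protonated vinyl ortho-quinone methide; ion pair with the catalyst anion) | COc1cc(C)c(O)c(c1)/C=C/[C+](C)CC1=C(CC(C)(C)O)C(=O)[C@@]2(C)CCC[C@]2(C)C1 | intermediate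
25 | (3aS,7aR)-5-(2-hydroxy-2-methylpropyl)-6-{[(2R)-6-methoxy-2,8-dimethyl-2H-chromen-2-yl]methyl}-3a,7a-dimethyl-1,2,3,3a,7,7a-hexahydro-4H-inden-4-one (trans ring fusion) | COc1cc(C)c2c(c1)C=C[C@@](C)(CC1=C(CC(C)(C)O)C(=O)[C@@]3(C)CCC[C@]3(C)C1)O2 | target

**Step count and risks**

Total step count: 11. Longest linear sequence: 10 steps (steps 1 to 9, then 11); step 10 makes the phenol partner.

The step most likely to fail is the oxidative ring contraction of step 4, where the tertiary cation could instead eliminate or suffer a methyl shift. Its fallback uses the known epoxide-to-acylcyclopentane (Meinwald) rearrangement and sets out from acid 7. The acid is esterified (MeI, K2CO3, DMF) to methyl 2-[(1R)-1,2,3-trimethylcyclohex-2-en-1-yl]acetate F1. m-CPBA (CH2Cl2, NaHCO3, 0 °C) gives two epoxides, from which the isomer with oxygen anti to the ester arm, methyl 2-[(1R,2R,6S)-1,2,6-trimethyl-7-oxabicyclo[4.1.0]heptan-2-yl]acetate F2, is separated. A bulky Lewis acid, MeAl(OAr)2 (Ar = 4-bromo-2,6-di-tert-butylphenyl), in CH2Cl2 at −78 °C then moves the quaternary ring carbon anti to the breaking C–O bond. This gives keto ester 11, where the fallback comes back to the route (NaOMe closure and allylation of step 5).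

The second is the chiral-acid chromene annulation of step 11, which may give low selectivity at C2 or be too slow in the Friedel–Crafts stage. Its fallback sets C2 by known palladium allylic etherification and ring-closing metathesis and sets out from enal 19.
- NaBH4–CeCl3·7H2O (MeOH, −78 °C) reduces only the aldehyde to (3aS,7aR)-6-[(2E)-4-hydroxy-2-methylbut-2-en-1-yl]-5-(2-hydroxy-2-methylpropyl)-3a,7a-dimethyl-1,2,3,3a,7,7a-hexahydro-4H-inden-4-one F5.
- ClCO2Me–pyridine converts the primary alcohol into (2E)-4-[(3aS,7aR)-5-(2-hydroxy-2-methylpropyl)-3a,7a-dimethyl-4-oxo-2,3,3a,4,7,7a-hexahydro-1H-inden-6-yl]-3-methylbut-2-en-1-yl methyl carbonate F6.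
- Phenol 22 is ortho-formylated (MgCl2, Et3N, paraformaldehyde, MeCN) to 2-hydroxy-5-methoxy-3-methylbenzaldehyde F7 and methylenated (Ph3PCH3Br, KN(SiMe3)2, THF) to 2-ethenyl-4-methoxy-6-methylphenol F8.
- Pd2(dba)3·CHCl3 and the C2-symmetric trans-cyclohexane-1,2-diamine bis(2-diphenylphosphinobenzamide) ligand (CH2Cl2, 25 °C) join F6 and F8 at the tertiary allyl terminus to give (3aS,7aR)-6-[(2R)-2-(2-ethenyl-4-methoxy-6-methylphenoxy)-2-methylbut-3-en-1-yl]-5-(2-hydroxy-2-methylpropyl)-3a,7a-dimethyl-1,2,3,3a,7,7a-hexahydro-4H-inden-4-one F9.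
- Ring-closing metathesis (second-generation Grubbs catalyst RuCl2(PCy3)(H2IMes)(=CHPh), CH2Cl2, 40 °C) closes the pyran and arrives at target 25.

The third is the hydration of step 7, where hydrogen-atom transfer could touch the triflate-bearing enone or the new alcohol could cyclise onto C-6 before it is silylated. Its fallback brings the side chain in already oxygenated and sets out from dione 12 (step 5 stopped and acidified before the allylation). The known organocatalytic three-component reductive alkylation of cyclic 1,3-diones (L-proline 20 mol%, Hantzsch ester, CH2Cl2, 25 °C) is run on 2-methyl-2-[(trimethylsilyl)oxy]propanal F3, itself made by i-Bu2AlH reduction (CH2Cl2, −78 °C) of commercial 2-methyl-2-[(trimethylsilyl)oxy]propanenitrile. This gives (3aS,7aR)-3a,7a-dimethyl-5-{2-methyl-2-[(trimethylsilyl)oxy]propyl}hexahydro-1H-indene-4,6(5H,7H)-dione F4. Triflation as in step 6 (Tf2O, 2,6-lutidine, CH2Cl2, −78 °C) comes back to the route at 16.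

Further compounds
F1 | step 4 | methyl 2-[(1R)-1,2,3-trimethylcyclohex-2-en-1-yl]acetate | CC1=C(C)[C@@](C)(CC(=O)OC)CCC1
F2 | step 4 | methyl 2-[(1R,2R,6S)-1,2,6-trimethyl-7-oxabicyclo[4.1.0]heptan-2-yl]acetate | C[C@@]12O[C@]1(C)[C@@](C)(CC(=O)OC)CCC2
F3 | step 7 | 2-methyl-2-[(trimethylsilyl)oxy]propanal | CC(C)(C=O)O[Si](C)(C)C
F4 | step 7 | (3aS,7aR)-3a,7a-dimethyl-5-{2-methyl-2-[(trimethylsilyl)oxy]propyl}hexahydro-1H-indene-4,6(5H,7H)-dione | O=C1[C@@]2(C)CCC[C@]2(C)CC(=O)C1CC(C)(C)O[Si](C)(C)C
F5 | step 11 | (3aS,7aR)-6-[(2E)-4-hydroxy-2-methylbut-2-en-1-yl]-5-(2-hydroxy-2-methylpropyl)-3a,7a-dimethyl-1,2,3,3a,7,7a-hexahydro-4H-inden-4-one | O=C1[C@@]2(C)CCC[C@]2(C)CC(C/C(C)=C/CO)=C1CC(C)(C)O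
F6 | step 11 | (2E)-4-[(3aS,7aR)-5-(2-hydroxy-2-methylpropyl)-3a,7a-dimethyl-4-oxo-2,3,3a,4,7,7a-hexahydro-1H-inden-6-yl]-3-methylbut-2-en-1-yl methyl carbonate | O=C1[C@@]2(C)CCC[C@]2(C)CC(C/C(C)=C/COC(=O)OC)=C1CC(C)(C)O
F7 | step 11 | 2-hydroxy-5-methoxy-3-methylbenzaldehyde | COc1cc(C)c(O)c(C=O)c1
F8 | step 11 | 2-ethenyl-4-methoxy-6-methylphenol | COc1cc(C)c(O)c(C=C)c1
F9 | step 11 | (3aS,7aR)-6-[(2R)-2-(2-ethenyl-4-methoxy-6-methylphenoxy)-2-methylbut-3-en-1-yl]-5-(2-hydroxy-2-methylpropyl)-3a,7a-dimethyl-1,2,3,3a,7,7a-hexahydro-4H-inden-4-one | C=C[C@@](C)(CC1=C(CC(C)(C)O)C(=O)[C@@]2(C)CCC[C@]2(C)C1)Oc1c(C)cc(OC)cc1C=C
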